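**Retrosynthetic overview**
- The target is opened at the C8 ester: a late acylation joins the bicyclic core diol (17 non-hydrogen atoms) with a bis-allyl-protected orsellinoyl chloride, and deallylation follows.
- The pyran ring (last ring formed) comes from a gold-catalysed 6-endo-dig hydroalkoxylation of an enynone triol. The enynyl chain is installed by conjugate alkynylation and Saegusa oxidation, using (E)-pent-3-en-1-yne made in its own branch.
- The carbocycle (first ring formed) comes from a catalytic enantioselective Diels–Alder reaction of 1-acetoxy-2-methylbutadiene with N-acryloyl oxazolidinone, which sets C8 and C8a. Anti dihydroxylation then sets C7.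
- The aromatic ring is built separately from methyl acetoacetate and methyl crotonate (Michael–Dieckmann, then aromatisation).

Assumption: atom labels (C1, O2, C3 … C8a) follow the isochromene numbering of the target; (1E)-1-bromoprop-1-ene is used as the pure E isomer.

**Fragment A: core diol**

Step 1
Reactants: 1 (2E)-2-methylbut-2-enal
Product: 2 (1E)-2-methylbuta-1,3-dien-1-yl acetate
Conditions: isopropenyl acetate (3 equiv), TsOH·H2O (2 mol%), 95 °C, acetone distilled off; fractional distillation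
Reagents that add atoms: isopropenyl acetate, CC(=C)OC(C)=O
Why: Acid-catalysed enol acetylation of the γ-enolisable enal traps the s-trans dienol as the (1E)-dienyl acetate (the isomer that reacts in the cycloaddition); no stereocentre is formed.

Step 2
Reactants: 3 1,3-oxazolidin-2-one; 4 prop-2-enoyl chloride
Product: 5 3-(prop-2-enoyl)-1,3-oxazolidin-2-one
Conditions: Et3N (1.3 equiv), LiCl (1.1 equiv), THF, −20 → 20 °C
Reagents that add atoms: none
Why: N-acylation of the carbamate under mild amine/LiCl conditions gives the two-point-binding dienophile without polymerising the acrylate.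

Step 3
Reactants: 2 (1E)-2-methylbuta-1,3-dien-1-yl acetate; 5 3-(prop-2-enoyl)-1,3-oxazolidin-2-one
Product: 6 3-{[(1R,2R)-2-(acetyloxy)-3-methylcyclohex-3-en-1-yl]carbonyl}-1,3-oxazolidin-2-one
Conditions: [Cu((R,R)-t-Bu-box)](SbF6)2 (10 mol%; t-Bu-box = 2,2'-(propane-2,2-diyl)bis(4-tert-butyl-4,5-dihydro-1,3-oxazole)), 2 (2 equiv), CH2Cl2, 0 → 25 °C; minor exo isomer removed by chromatography
Reagents that add atoms: none
Why: In this enantioselective Diels–Alder reaction the divalent copper bis(oxazoline) complex chelates the imide in a square-planar s-cis form, and the diene adds endo to the Cα Si face with its acetoxy terminus bonding to Cα ("ortho" rule), which sets C8a and the cis C8 acetate together.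

Step 4
Reactants: 6 3-{[(1R,2R)-2-(acetyloxy)-3-methylcyclohex-3-en-1-yl]carbonyl}-1,3-oxazolidin-2-one
Product: 7 (1R,6S)-6-(hydroxymethyl)-2-methylcyclohex-2-en-1-ol
Conditions: LiBH4 (4 equiv), MeOH (4 equiv), THF, 0 → 25 °C
Reagents that add atoms: none
Why: Hydride reduction of the exocyclic imide carbonyl and of the acetate releases the cis-1,3-diol without touching either stereocentre.

Step 5
Reactants: 7 (1R,6S)-6-(hydroxymethyl)-2-methylcyclohex-2-en-1-ol
Product: 8 (4aS,8aR)-2,2,8-trimethyl-4a,5,6,8a-tetrahydro-4H-1,3-benzodioxine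
Conditions: 2,2-dimethoxypropane (3 equiv), PPTS (5 mol%), CH2Cl2, 25 °C
Reagents that add atoms: 2,2-dimethoxypropane, COC(C)(C)OC
Why: Transacetalisation ties the cis C8 and C1 hydroxyls into a cis-fused 1,3-dioxane (acetonide), which protects both and shields one ring face.

Step 6
Reactants: 8 (4aS,8aR)-2,2,8-trimethyl-4a,5,6,8a-tetrahydro-4H-1,3-benzodioxine
Product: 9 (4aS,7R,8R,8aR)-2,2,8-trimethylhexahydro-4H-1,3-benzodioxine-7,8-diol
Conditions: OsO4 (3 mol%), NMO (1.5 equiv), acetone/H2O 5:1, 25 °C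
Reagents that add atoms: N-methylmorpholine N-oxide, C[N+]1([O-])CCOCC1; water, O; OsO4 (catalytic oxygen carrier), O=[Os](=O)(=O)=O
Why: Upjohn syn-dihydroxylation occurs on the convex face, anti to the allylic C–O bond of the cis-fused acetonide, so the new tertiary hydroxyl at C7 is trans to the C8 oxygen as in the target.

Step 7
Reactants: 9 (4aS,7R,8R,8aR)-2,2,8-trimethylhexahydro-4H-1,3-benzodioxine-7,8-diol
Product: 10 (4aS,8S,8aR)-8-hydroxy-2,2,8-trimethyl-4a,5,6,8a-tetrahydro-4H-1,3-benzodioxin-7(8H)-one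
Conditions: IBX (1.5 equiv), DMSO, 25 °C
Reagents that add atoms: none
Why: Hypervalent-iodine oxidation converts the secondary carbinol of the 1,2-diol into the C6 ketone without glycol cleavage and leaves the tertiary carbinol centre unchanged.

Step 8
Reactants: 10 (4aS,8S,8aR)-8-hydroxy-2,2,8-trimethyl-4a,5,6,8a-tetrahydro-4H-1,3-benzodioxin-7(8H)-one
Product: 11 {[(4aS,8S,8aR)-2,2,8-trimethyl-8-[(trimethylsilyl)oxy]-4a,5,8,8a-tetrahydro-4H-1,3-benzodioxin-7-yl]oxy}(trimethyl)silane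
Conditions: TMSOTf (2.6 equiv), Et3N (4 equiv), CH2Cl2, −20 → 0 °C
Reagents that add atoms: trimethylsilyl triflate, C[Si](C)(C)OS(=O)(=O)C(F)(F)F
Why: Soft enolisation and silylation give a single silyl enol ether, because the other α-carbon is quaternary, and cap the tertiary alcohol as its TMS ether.

Step 9
Reactants: 11 {[(4aS,8S,8aR)-2,2,8-trimethyl-8-[(trimethylsilyl)oxy]-4a,5,8,8a-tetrahydro-4H-1,3-benzodioxin-7-yl]oxy}(trimethyl)silane
Product: 12 (4aS,8S,8aR)-2,2,8-trimethyl-8-[(trimethylsilyl)oxy]-4a,8a-dihydro-4H-1,3-benzodioxin-7(8H)-one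
Conditions: Pd(OAc)2 (1.05 equiv), MeCN, 25 °C
Reagents that add atoms: none
Why: Saegusa–Ito oxidation (palladium enolate, then β-hydride elimination) gives the C4a=C5 enone regiospecifically.

**Fragment C: enyne**

Step 10
Reactants: 13 (1E)-1-bromoprop-1-ene; 14 ethynyl(trimethyl)silane
Product: 15 trimethyl[(3E)-pent-3-en-1-yn-1-yl]silane
Conditions: PdCl2(PPh3)2 (2 mol%), CuI (4 mol%), Et3N, 25 °C, sealed flask
Reagents that add atoms: none
Why: Sonogashira coupling of the vinyl bromide proceeds with retention of the E geometry.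

Step 11
Reactants: 15 trimethyl[(3E)-pent-3-en-1-yn-1-yl]silane
Product: 16 (3E)-pent-3-en-1-yne
Conditions: K2CO3 (0.2 equiv), MeOH, 0 °C; extracted into Et2O, washed, dried over 4 Å sieves, kept as a titrated solution
Reagents that add atoms: none
Why: Base-catalysed methanolysis of the alkynyl C–Si bond (protodesilylation) liberates the volatile terminal enyne.

**Joining fragment C and closing the pyran**

Step 12
Reactants: 16 (3E)-pent-3-en-1-yne; 12 (4aS,8S,8aR)-2,2,8-trimethyl-8-[(trimethylsilyl)oxy]-4a,8a-dihydro-4H-1,3-benzodioxin-7(8H)-one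
Product: 19 tert-butyl(dimethyl){[(4aS,5R,8S,8aR)-2,2,8-trimethyl-5-[(3E)-pent-3-en-1-yn-1-yl]-8-[(trimethylsilyl)oxy]-4a,5,8,8a-tetrahydro-4H-1,3-benzodioxin-7-yl]oxy}silane, via lithium (3E)-pent-3-en-1-yn-1-ide 17 (not isolated), via bromo[(3E)-pent-3-en-1-yn-1-yl]zinc 18 (not isolated)
Conditions: 16, n-BuLi, Et2O/THF, −78 °C; ZnBr2, 0 °C; then 12, TBSOTf (1.5 equiv), −40 → 0 °C
Reagents that add atoms: tert-butyldimethylsilyl triflate, CC(C)(C)[Si](C)(C)OS(=O)(=O)C(F)(F)F (n-BuLi, [Li]CCCC, and ZnBr2, Br[Zn]Br, leave metal atoms only in 17 and 18)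
Why: Silyl-triflate-promoted conjugate addition of the alkynylzinc reagent to the cyclic enone (1,4-alkynylation) traps the adduct as its TBS enol ether, with the alkynyl group expected anti to the ring-fusion substituent at a centre that becomes sp2 in the next step.

Step 13
Reactants: 19 tert-butyl(dimethyl){[(4aS,5R,8S,8aR)-2,2,8-trimethyl-5-[(3E)-pent-3-en-1-yn-1-yl]-8-[(trimethylsilyl)oxy]-4a,5,8,8a-tetrahydro-4H-1,3-benzodioxin-7-yl]oxy}silane
Product: 20 (4aS,8S,8aR)-2,2,8-trimethyl-5-[(3E)-pent-3-en-1-yn-1-yl]-8-[(trimethylsilyl)oxy]-4a,8a-dihydro-4H-1,3-benzodioxin-7(8H)-one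
Conditions: Pd(OAc)2 (1.1 equiv), MeCN, 40 °C
Reagents that add atoms: none
Why: A second Saegusa–Ito oxidation restores the C4a=C5 enone, now carrying the enynyl chain on its β-carbon.

Step 14
Reactants: 20 (4aS,8S,8aR)-2,2,8-trimethyl-5-[(3E)-pent-3-en-1-yn-1-yl]-8-[(trimethylsilyl)oxy]-4a,8a-dihydro-4H-1,3-benzodioxin-7(8H)-one
Product: 21 (4S,5R,6S)-5,6-dihydroxy-4-(hydroxymethyl)-6-methyl-3-[(3E)-pent-3-en-1-yn-1-yl]cyclohex-2-en-1-one
Conditions: AcOH/THF/H2O 3:1:1, 40 °C
Reagents that add atoms: none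
Why: Mild acid hydrolysis removes the acetonide and the tertiary TMS ether without affecting any stereocentre.

Step 15
Reactants: 21 (4S,5R,6S)-5,6-dihydroxy-4-(hydroxymethyl)-6-methyl-3-[(3E)-pent-3-en-1-yn-1-yl]cyclohex-2-en-1-one
Product: 22 (7S,8R,8aS)-7,8-dihydroxy-7-methyl-3-[(1E)-prop-1-en-1-yl]-8,8a-dihydro-1H-isochromen-6(7H)-one
Conditions: AuCl(PPh3) (5 mol%), AgOTf (5 mol%), CH2Cl2, 25 °C
Reagents that add atoms: none
Why: In this gold-catalysed 6-endo-dig hydroalkoxylation (cycloisomerisation) the primary hydroxyl attacks the alkyne carbon δ to the ketone, the electrophilic vinylogous position, whereas the C8 hydroxyl could only close by forming a bridgehead alkene.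

**Fragment B: aroyl chloride**

Step 16
Reactants: 23 methyl 3-oxobutanoate; 24 methyl (2E)-but-2-enoate
Product: 26 methyl 2-methyl-4,6-dioxocyclohexane-1-carboxylate, via dimethyl 2-acetyl-3-methylpentanedioate 25 (not isolated)
Conditions: NaOMe (1.1 equiv), MeOH, reflux; then aq. HCl
Reagents that add atoms: none
Why: Tandem Michael addition and Dieckmann (Claisen) cyclisation builds the six-membered 1,3-dione, whose stereocentres are lost on aromatisation.

Step 17
Reactants: 26 methyl 2-methyl-4,6-dioxocyclohexane-1-carboxylate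
Product: 27 methyl 3,5-dibromo-2,4-dihydroxy-6-methylbenzoate
Conditions: Br2 (3.0 equiv), AcOH, 25 → 50 °C
Reagents that add atoms: bromine, BrBr
Why: Bromination and dehydrobromination aromatise the cyclic 1,3-dione to the resorcinol and brominate both activated ring positions.

Step 18
Reactants: 27 methyl 3,5-dibromo-2,4-dihydroxy-6-methylbenzoate
Product: 28 methyl 2,4-dihydroxy-6-methylbenzoate
Conditions: H2 (1 atm), 10% Pd/C, Et3N (2.2 equiv), MeOH, 25 °C
Reagents that add atoms: none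
Why: Catalytic hydrogenolysis cleaves both aryl C–Br bonds to give methyl orsellinate.

Step 19
Reactants: 28 methyl 2,4-dihydroxy-6-methylbenzoate
Product: 29 methyl 6-methyl-2,4-bis(prop-2-en-1-yloxy)benzoate
Conditions: allyl bromide (2.5 equiv), K2CO3 (3 equiv), DMF, 60 °C
Reagents that add atoms: allyl bromide, C=CCBr
Why: Williamson etherification protects both phenols as allyl ethers, which can later be removed under neutral palladium catalysis.

Step 20
Reactants: 29 methyl 6-methyl-2,4-bis(prop-2-en-1-yloxy)benzoate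
Product: 30 6-methyl-2,4-bis(prop-2-en-1-yloxy)benzoic acid
Conditions: KOH (5 equiv), MeOH/H2O 3:1, 80 °C; then aq. HCl
Reagents that add atoms: potassium hydroxide, [K+].[OH-]
Why: Forcing saponification cleaves the hindered ortho,ortho-disubstituted methyl ester.

Step 21
Reactants: 30 6-methyl-2,4-bis(prop-2-en-1-yloxy)benzoic acid
Product: 31 6-methyl-2,4-bis(prop-2-en-1-yloxy)benzoyl chloride
Conditions: (COCl)2 (1.5 equiv), DMF (cat.), CH2Cl2, 0 → 25 °C; evaporated, used crude
Reagents that add atoms: oxalyl chloride, ClC(=O)C(Cl)=O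
Why: Vilsmeier-type activation converts the acid into the acid chloride needed to acylate a hindered alcohol.

**Late coupling and deprotection**

Step 22
Reactants: 22 (7S,8R,8aS)-7,8-dihydroxy-7-methyl-3-[(1E)-prop-1-en-1-yl]-8,8a-dihydro-1H-isochromen-6(7H)-one; 31 6-methyl-2,4-bis(prop-2-en-1-yloxy)benzoyl chloride
Product: 32 (7S,8R,8aS)-7-hydroxy-7-methyl-6-oxo-3-[(1E)-prop-1-en-1-yl]-6,7,8,8a-tetrahydro-1H-isochromen-8-yl 6-methyl-2,4-bis(prop-2-en-1-yloxy)benzoate
Conditions: 31 (1.5 equiv), Et3N (3 equiv), DMAP (1 equiv), CH2Cl2, 0 → 40 °C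
Reagents that add atoms: none
Why: DMAP-mediated acylation takes place at the only secondary hydroxyl (the tertiary C7 hydroxyl is inert), joining the two fragments with all three stereocentres retained.

Step 23
Reactants: 32 (7S,8R,8aS)-7-hydroxy-7-methyl-6-oxo-3-[(1E)-prop-1-en-1-yl]-6,7,8,8a-tetrahydro-1H-isochromen-8-yl 6-methyl-2,4-bis(prop-2-en-1-yloxy)benzoate
Product: 33 (7S,8R,8aS)-7-hydroxy-7-methyl-6-oxo-3-[(1E)-prop-1-en-1-yl]-6,7,8,8a-tetrahydro-1H-isochromen-8-yl 2,4-dihydroxy-6-methylbenzoate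
Conditions: Pd(PPh3)4 (5 mol%), morpholine (10 equiv), THF, 25 °C
Reagents that add atoms: none
Why: Palladium-catalysed allyl transfer to morpholine (Tsuji–Trost deallylation) frees both phenols under neutral conditions that leave the dienone, the ester and the stereocentres untouched.

**Compound list**
1 | (2E)-2-methylbut-2-enal | C/C=C(\C)C=O | starting material
2 | (1E)-2-methylbuta-1,3-dien-1-yl acetate | CC(=O)O/C=C(\C)C=C | intermediate
3 | 1,3-oxazolidin-2-one | O=C1NCCO1 | starting material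
4 | prop-2-enoyl chloride | C=CC(Cl)=O | starting material
5 | 3-(prop-2-enoyl)-1,3-oxazolidin-2-one | C=CC(=O)N1CCOC1=O | intermediate
6 | 3-{[(1R,2R)-2-(acetyloxy)-3-methylcyclohex-3-en-1-yl]carbonyl}-1,3-oxazolidin-2-one (cis) | C1CC=C(C)[C@H](OC(C)=O)[C@@H]1C(=O)N1CCOC1=O | intermediate
7 | (1R,6S)-6-(hydroxymethyl)-2-methylcyclohex-2-en-1-ol (cis) | C1CC=C(C)[C@H](O)[C@@H]1CO | intermediate
8 | (4aS,8aR)-2,2,8-trimethyl-4a,5,6,8a-tetrahydro-4H-1,3-benzodioxine | C1CC=C(C)[C@H](OC(C)(C)OC2)[C@@H]12 | intermediate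
9 | (4aS,7R,8R,8aR)-2,2,8-trimethylhexahydro-4H-1,3-benzodioxine-7,8-diol | C1C[C@@H](O)[C@@](C)(O)[C@H](OC(C)(C)OC2)[C@@H]12 | intermediate
10 | (4aS,8S,8aR)-8-hydroxy-2,2,8-trimethyl-4a,5,6,8a-tetrahydro-4H-1,3-benzodioxin-7(8H)-one | C1CC(=O)[C@@](C)(O)[C@H](OC(C)(C)OC2)[C@@H]12 | intermediate
11 | {[(4aS,8S,8aR)-2,2,8-trimethyl-8-[(trimethylsilyl)oxy]-4a,5,8,8a-tetrahydro-4H-1,3-benzodioxin-7-yl]oxy}(trimethyl)silane | C1C=C(O[Si](C)(C)C)[C@@](C)(O[Si](C)(C)C)[C@H](OC(C)(C)OC2)[C@@H]12 | intermediate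
12 | (4aS,8S,8aR)-2,2,8-trimethyl-8-[(trimethylsilyl)oxy]-4a,8a-dihydro-4H-1,3-benzodioxin-7(8H)-one | C1=CC(=O)[C@@](C)(O[Si](C)(C)C)[C@H](OC(C)(C)OC2)[C@@H]12 | intermediate
13 | (1E)-1-bromoprop-1-ene | C/C=C/Br | starting material
14 | ethynyl(trimethyl)silane | C#C[Si](C)(C)C | starting material
15 | trimethyl[(3E)-pent-3-en-1-yn-1-yl]silane | C/C=C/C#C[Si](C)(C)C | intermediate
16 | (3E)-pent-3-en-1-yne | C/C=C/C#C | intermediate
17 | lithium (3E)-pent-3-en-1-yn-1-ide | C/C=C/C#C[Li] | intermediate (not isolated)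
18 | bromo[(3E)-pent-3-en-1-yn-1-yl]zinc | C/C=C/C#C[Zn]Br | intermediate (not isolated)
19 | tert-butyl(dimethyl){[(4aS,5R,8S,8aR)-2,2,8-trimethyl-5-[(3E)-pent-3-en-1-yn-1-yl]-8-[(trimethylsilyl)oxy]-4a,5,8,8a-tetrahydro-4H-1,3-benzodioxin-7-yl]oxy}silane | C/C=C/C#C[C@H]1C=C(O[Si](C)(C)C(C)(C)C)[C@@](C)(O[Si](C)(C)C)[C@H](OC(C)(C)OC2)[C@@H]12 | intermediate
20 | (4aS,8S,8aR)-2,2,8-trimethyl-5-[(3E)-pent-3-en-1-yn-1-yl]-8-[(trimethylsilyl)oxy]-4a,8a-dihydro-4H-1,3-benzodioxin-7(8H)-one | C/C=C/C#CC1=CC(=O)[C@@](C)(O[Si](C)(C)C)[C@H](OC(C)(C)OC2)[C@@H]12 | intermediate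
21 | (4S,5R,6S)-5,6-dihydroxy-4-(hydroxymethyl)-6-methyl-3-[(3E)-pent-3-en-1-yn-1-yl]cyclohex-2-en-1-one | C/C=C/C#CC1=CC(=O)[C@@](C)(O)[C@H](O)[C@@H]1CO | intermediate
22 | (7S,8R,8aS)-7,8-dihydroxy-7-methyl-3-[(1E)-prop-1-en-1-yl]-8,8a-dihydro-1H-isochromen-6(7H)-one | C/C=C/C1=CC2=CC(=O)[C@@](C)(O)[C@H](O)[C@@H]2CO1 | intermediate
23 | methyl 3-oxobutanoate | CC(=O)CC(=O)OC | starting material
24 | methyl (2E)-but-2-enoate | C/C=C/C(=O)OC | starting material
25 | dimethyl 2-acetyl-3-methylpentanedioate (stereoisomer mixture) | COC(=O)CC(C)C(C(C)=O)C(=O)OC | intermediate (not isolated)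
26 | methyl 2-methyl-4,6-dioxocyclohexane-1-carboxylate (racemic, enolised) | COC(=O)C1C(C)CC(=O)CC1=O | intermediate
27 | methyl 3,5-dibromo-2,4-dihydroxy-6-methylbenzoate | COC(=O)c1c(C)c(Br)c(O)c(Br)c1O | intermediate
28 | methyl 2,4-dihydroxy-6-methylbenzoate | COC(=O)c1c(C)cc(O)cc1O | intermediate
29 | methyl 6-methyl-2,4-bis(prop-2-en-1-yloxy)benzoate | COC(=O)c1c(C)cc(OCC=C)cc1OCC=C | intermediate
30 | 6-methyl-2,4-bis(prop-2-en-1-yloxy)benzoic acid | OC(=O)c1c(C)cc(OCC=C)cc1OCC=C | intermediate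
31 | 6-methyl-2,4-bis(prop-2-en-1-yloxy)benzoyl chloride | ClC(=O)c1c(C)cc(OCC=C)cc1OCC=C | intermediate
32 | (7S,8R,8aS)-7-hydroxy-7-methyl-6-oxo-3-[(1E)-prop-1-en-1-yl]-6,7,8,8a-tetrahydro-1H-isochromen-8-yl 6-methyl-2,4-bis(prop-2-en-1-yloxy)benzoate | C/C=C/C1=CC2=CC(=O)[C@@](C)(O)[C@H](OC(=O)c3c(C)cc(OCC=C)cc3OCC=C)[C@@H]2CO1 | intermediate
33 | (7S,8R,8aS)-7-hydroxy-7-methyl-6-oxo-3-[(1E)-prop-1-en-1-yl]-6,7,8,8a-tetrahydro-1H-isochromen-8-yl 2,4-dihydroxy-6-methylbenzoate | C/C=C/C1=CC2=CC(=O)[C@@](C)(O)[C@H](OC(=O)c3c(C)cc(O)cc3O)[C@@H]2CO1 | target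

**Step count**
Total steps: 23.
Longest linear sequence: 14 steps (1 → 2 → 6 → 7 → 8 → 9 → 10 → 11 → 12 → 19 → 20 → 21 → 22 → 32 → 33; steps 1, 3–9, 12–15, 22 and 23).

**Three steps most likely to fail, with fallbacks**

Step 12 (conjugate alkynylation of the hindered α'-silyloxy enone). The risk is 1,2-addition or no reaction at the β-carbon next to the ring fusion. The fallback replaces conjugate addition by cross-coupling; it sets out from enone 12 and returns at enynone 20. Copper-catalysed conjugate borylation of 12 (B2pin2, CuCl, NaOt-Bu, DPEphos, MeOH, THF) gives the β-boryl ketone F1. Oxidation with NaBO3·4H2O gives the β-hydroxy ketone F2. Dess–Martin periodinane gives the 1,3-diketone F3. Tf2O with 2,6-lutidine at −78 °C gives the enol triflate F4, formed at the less hindered carbonyl remote from the quaternary carbinol. Sonogashira coupling of F4 with enyne 16 (PdCl2(PPh3)2, CuI, Et3N) then gives 20.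

Step 15 (gold-catalysed ring closure). The risks are competing 5-exo closure and acid sensitivity of the dienol ether. The fallback uses an electrophile-driven closure; it sets out from triol 21 and returns at core diol 22. Iodocyclisation (I2, NaHCO3, MeCN, 0 °C) gives the 4-iodo pyran F5, the 6-endo mode being favoured by the conjugating propenyl group. Palladium-catalysed formate reduction (Pd(OAc)2, PPh3, HCO2H, Et3N, DMF, 50 °C) removes the iodine and gives 22.

Step 22 (acylation of a hindered secondary alcohol with an ortho,ortho-disubstituted aroyl chloride). The risk is low conversion. The fallback transfers the acyl group from a benzodioxinone, whose acyl carbon is far less shielded; it sets out from methyl orsellinate 28 together with core diol 22 and returns at target 33. Hydrolysis of 28 (LiOH, THF/H2O, 25 °C) gives orsellinic acid F6. Acetone with TFAA/TFA gives the hydroxy benzodioxinone F7. Allylation (allyl bromide, K2CO3) gives the allyloxy benzodioxinone F8. The sodium alkoxide of 22 (NaN(SiMe3)2, THF, −78 → 0 °C) opens F8, with loss of acetone, to the mono-allyl salicylate ester F9. Deallylation as in step 23 (Pd(PPh3)4, morpholine) gives 33.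

**Further compounds**
F1 | step 12 | β-boryl ketone (pinacolboryl group at the enone β-carbon of 12, anti to the ring-fusion CH2O) | CC1(C)OB(OC1(C)C)[C@H]1CC(=O)[C@@](C)(O[Si](C)(C)C)[C@H](OC(C)(C)OC2)[C@@H]12
F2 | step 12 | β-hydroxy ketone | O[C@H]1CC(=O)[C@@](C)(O[Si](C)(C)C)[C@H](OC(C)(C)OC2)[C@@H]12
F3 | step 12 | 1,3-diketone | O=C1CC(=O)[C@@](C)(O[Si](C)(C)C)[C@H](OC(C)(C)OC2)[C@@H]12
F4 | step 12 | enol triflate | O=S(=O)(OC1=CC(=O)[C@@](C)(O[Si](C)(C)C)[C@H](OC(C)(C)OC2)[C@@H]12)C(F)(F)F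
F5 | step 15 | 4-iodo pyran ((7S,8R,8aS)-7,8-dihydroxy-4-iodo-7-methyl-3-[(1E)-prop-1-en-1-yl]-8,8a-dihydro-1H-isochromen-6(7H)-one) | C/C=C/C1=C(I)C2=CC(=O)[C@@](C)(O)[C@H](O)[C@@H]2CO1
F6 | step 22 | orsellinic acid (2,4-dihydroxy-6-methylbenzoic acid) | Cc1cc(O)cc(O)c1C(O)=O
F7 | step 22 | hydroxy benzodioxinone (7-hydroxy-2,2,5-trimethyl-4H-1,3-benzodioxin-4-one) | Cc1cc(O)cc2OC(C)(C)OC(=O)c12
F8 | step 22 | allyloxy benzodioxinone (2,2,5-trimethyl-7-(prop-2-en-1-yloxy)-4H-1,3-benzodioxin-4-one) | Cc1cc(OCC=C)cc2OC(C)(C)OC(=O)c12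
F9 | step 22 | mono-allyl salicylate ester (8-O-[2-hydroxy-6-methyl-4-(prop-2-en-1-yloxy)benzoyl] derivative of 22) | C/C=C/C1=CC2=CC(=O)[C@@](C)(O)[C@H](OC(=O)c3c(C)cc(OCC=C)cc3O)[C@@H]2CO1
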